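**Assumption:** the SMILES is read as the (3R,4R) lactone (the two benzyl groups trans, the 3‑OH cis to the C4 benzyl). Compounds 1, 3 and 6 are taken as commercial. This route has not been run; stereochemical outcomes are predicted from transition-state analysis.

## Retrosynthetic overview

1. Target 11 ⇐ global hydrogenolysis of the tri‑O‑benzyl lactone 10. The classical late-stage α‑hydroxylation of a dibenzylbutyrolactone enolate is avoided.
2. Lactone 10 (the only ring, formed second to last) ⇐ ozonolysis/NaBH4/lactonisation of the γ,δ‑unsaturated α‑benzyloxy acid 9; the propenyl group is a latent C5–O.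
3. Acid 9 ⇐ chelation-controlled Ireland–Claisen rearrangement of ester 8. This key step makes the C3–C4 bond and both stereocentres at once, with 1,3‑chirality transfer from a sacrificial (R)‑carbinol.
4. Ester 8 ⇐ (R,Z)‑allylic alcohol 5 + racemic α‑benzyloxy acid 7.
5. 5 ⇐ (R)‑but‑3‑yn‑2‑ol 3 + benzylic bromide 2 (Cu coupling, then Lindlar); 7 ⇐ benzyloxyacetic acid 6 + 2.

## Route

**Step 1**
Reactants: 1, 4‑(benzyloxy)‑3‑methoxybenzyl alcohol
Product: 2, 4‑(benzyloxy)‑3‑methoxybenzyl bromide
Conditions: PBr3 (0.4 equiv), Et2O, 0 °C, 1 h; used crude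
Reagents that add atoms: phosphorus tribromide, BrP(Br)Br
Why: Standard SN2 bromination of an activated benzylic alcohol via its phosphite ester; no stereocentre is involved.

**Step 2**
Reactants: 3, (R)‑but‑3‑yn‑2‑ol; 2, 4‑(benzyloxy)‑3‑methoxybenzyl bromide
Product: 4, (R)‑5‑[4‑(benzyloxy)‑3‑methoxyphenyl]pent‑3‑yn‑2‑ol
Conditions: 3, EtMgBr (2.1 equiv), THF, 0 °C → rt; CuBr·SMe2 (10 mol %); then 2 (1.2 equiv), rt → 45 °C
Reagents that add atoms: none
Why: Copper-catalysed sp–sp3 coupling of the alkynyl Grignard (the hydroxyl is masked in situ as its magnesium alkoxide) with a reactive benzylic bromide; the carbinol centre is not touched and stays R.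

**Step 3**
Reactants: 4, (R)‑5‑[4‑(benzyloxy)‑3‑methoxyphenyl]pent‑3‑yn‑2‑ol
Product: 5, (2R,3Z)‑5‑[4‑(benzyloxy)‑3‑methoxyphenyl]pent‑3‑en‑2‑ol
Conditions: H2 (1 atm), Lindlar catalyst, quinoline, EtOAc, rt, stopped at 1 equiv H2
Reagents that add atoms: none
Why: Lindlar syn semi-hydrogenation gives the Z‑alkene needed for the anti Claisen outcome, and the poisoned catalyst leaves the aryl benzyl ether intact.

**Step 4**
Reactants: 6, 2‑(benzyloxy)acetic acid; 2, 4‑(benzyloxy)‑3‑methoxybenzyl bromide
Product: 7, rac‑2‑(benzyloxy)‑3‑[4‑(benzyloxy)‑3‑methoxyphenyl]propanoic acid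
Conditions: LDA (2.2 equiv), THF, −78 °C, 1 h; then 2, DMPU, −78 → −20 °C; H3O+
Reagents that add atoms: none
Why: C‑alkylation of the carboxylate enolate dianion of an α‑alkoxy acid by a benzylic bromide; the product can be racemic because this centre is planarised again in Step 6.

**Step 5**
Reactants: 5, (2R,3Z)‑5‑[4‑(benzyloxy)‑3‑methoxyphenyl]pent‑3‑en‑2‑ol; 7, rac‑2‑(benzyloxy)‑3‑[4‑(benzyloxy)‑3‑methoxyphenyl]propanoic acid
Product: 8, (2R,3Z)‑5‑[4‑(benzyloxy)‑3‑methoxyphenyl]pent‑3‑en‑2‑yl 2‑(benzyloxy)‑3‑[4‑(benzyloxy)‑3‑methoxyphenyl]propanoate (about 1:1 epimers at the acyl α‑carbon, inconsequential)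
Conditions: EDC·HCl, DMAP (cat.), CH2Cl2, 0 °C → rt
Reagents that add atoms: none
Why: Steglich esterification forms the acyl–oxygen bond without breaking the carbinol C–O bond, so the (R) centre and the Z‑alkene are retained.

**Step 6 (key step)**
Reactants: 8, the ester from Step 5
Product: 9, (2R,3R,4E)‑2‑(benzyloxy)‑2,3‑bis[4‑(benzyloxy)‑3‑methoxybenzyl]hex‑4‑enoic acid
Conditions: LDA (1.3 equiv), THF, −78 °C, 1 h; TMSCl/Et3N, −78 °C → rt (45 °C if needed); then 1 M HCl
Reagents that add atoms: none
Why: Chelation-controlled Ireland–Claisen rearrangement: Li chelation between the enolate oxygen and the α‑OBn fixes the ketene acetal geometry (OBn cis to OSi), and the chair [3,3] transition state with the carbinol methyl equatorial (the other chair has a 1,3‑diaxial Me/CH2Ar clash with the Z‑alkene) sets C2 and C3 together as the 2,3‑anti (2R,3R) isomer while the (R)‑carbinol centre is consumed.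

**Step 7**
Reactants: 9, the hexenoic acid from Step 6
Product: 10, (3R,4R)‑3‑(benzyloxy)‑3,4‑bis[4‑(benzyloxy)‑3‑methoxybenzyl]dihydrofuran‑2(3H)‑one
Conditions: O3, CH2Cl2/MeOH (4:1), −78 °C, Sudan Red 7B end-point; NaBH4, −78 → 0 °C; then 1 M HCl, rt (cat. TsOH, CH2Cl2 if needed); the minor diastereomer is removed here by chromatography/crystallisation
Reagents that add atoms: ozone, [O-][O+]=O (supplies the ring oxygen)
Why: Ozonolysis with reductive work-up turns the propenyl group into CH2OH, and the resulting γ‑hydroxy acid lactonises spontaneously; neither stereocentre is epimerisable (C3 quaternary, C4 not α to the carbonyl).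

**Step 8**
Reactants: 10, the tri‑O‑benzyl lactone
Product: 11, (+)‑nortrachelogenin, (3R,4R)‑3‑hydroxy‑3,4‑bis(4‑hydroxy‑3‑methoxybenzyl)dihydrofuran‑2(3H)‑one
Conditions: H2 (1 atm), 10 % Pd/C (or Pd(OH)2/C), EtOAc/MeOH, rt
Reagents that add atoms: none
Why: Hydrogenolysis cleaves the two aryl benzyl ethers and the tertiary alkyl benzyl ether at their PhCH2–O bonds, while the lactone, the ArCH2–C bonds and both stereocentres are inert.

## Compound list

1 | 4‑(benzyloxy)‑3‑methoxybenzyl alcohol | COc1cc(CO)ccc1OCc1ccccc1 | starting material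
2 | 4‑(benzyloxy)‑3‑methoxybenzyl bromide | COc1cc(CBr)ccc1OCc1ccccc1 | intermediate
3 | (R)‑but‑3‑yn‑2‑ol | C[C@@H](O)C#C | starting material
4 | (R)‑5‑[4‑(benzyloxy)‑3‑methoxyphenyl]pent‑3‑yn‑2‑ol | C[C@@H](O)C#CCc1ccc(OCc2ccccc2)c(OC)c1 | intermediate
5 | (2R,3Z)‑5‑[4‑(benzyloxy)‑3‑methoxyphenyl]pent‑3‑en‑2‑ol | C[C@@H](O)/C=C\Cc1ccc(OCc2ccccc2)c(OC)c1 | intermediate
6 | 2‑(benzyloxy)acetic acid | OC(=O)COCc1ccccc1 | starting material
7 | rac‑2‑(benzyloxy)‑3‑[4‑(benzyloxy)‑3‑methoxyphenyl]propanoic acid | OC(=O)C(Cc1ccc(OCc2ccccc2)c(OC)c1)OCc1ccccc1 | intermediate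
8 | (2R,3Z)‑5‑[4‑(benzyloxy)‑3‑methoxyphenyl]pent‑3‑en‑2‑yl 2‑(benzyloxy)‑3‑[4‑(benzyloxy)‑3‑methoxyphenyl]propanoate | C[C@@H](OC(=O)C(Cc1ccc(OCc2ccccc2)c(OC)c1)OCc1ccccc1)/C=C\Cc1ccc(OCc2ccccc2)c(OC)c1 | intermediate
9 | (2R,3R,4E)‑2‑(benzyloxy)‑2,3‑bis[4‑(benzyloxy)‑3‑methoxybenzyl]hex‑4‑enoic acid | OC(=O)[C@@](OCc1ccccc1)(Cc1ccc(OCc2ccccc2)c(OC)c1)[C@H](Cc1ccc(OCc2ccccc2)c(OC)c1)/C=C/C | intermediate
10 | (3R,4R)‑3‑(benzyloxy)‑3,4‑bis[4‑(benzyloxy)‑3‑methoxybenzyl]dihydrofuran‑2(3H)‑one | COc1cc(C[C@@H]2COC(=O)[C@@]2(OCc2ccccc2)Cc2ccc(OCc3ccccc3)c(OC)c2)ccc1OCc1ccccc1 | intermediate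
11 | (+)‑nortrachelogenin | COc1cc(C[C@@H]2COC(=O)[C@@]2(O)Cc2ccc(O)c(OC)c2)ccc1O | target

## Summary

Total step count: 8.
Longest linear sequence: 7 steps (Steps 1 → 2 → 3 → 5 → 6 → 7 → 8); Step 4 is a one-step side branch from 6 and 2.

Steps most likely to fail, each with a fallback:

1. **Step 6 (Ireland–Claisen forming a fully substituted carbinol carbon next to a tertiary centre from a Z‑allyl ester).** The risks are sluggish enolisation, chair/boat leakage and a modest d.r. Fallback: split the stereocontrol. Rearrange the simple benzyloxyacetate ester of 5 (a standard chelated glycolate Claisen that sets only C4), carry the product through ozonolysis/NaBH4 to the 3‑benzyloxy‑4‑benzyl lactone, then benzylate its lithium enolate with 2. Alkylation anti to the C4 substituent gives the same trans-dibenzyl, cis‑OBn arrangement as 10.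

2. **Step 2 (Cu-catalysed alkynyl–benzyl coupling on an unprotected alkynol with an electron-rich, labile bromide).** The risks are Wurtz homocoupling and alkyne–allene isomerisation. Fallback: build the Z‑alkene by sp2–sp3 coupling instead. Convert the TBS ether of 3 to the iodoalkyne, reduce with diimide to the (Z)‑vinyl iodide, run a Pd-catalysed Negishi coupling with the benzylic zinc reagent derived from 2, then remove TBS. This gives 5 directly and also removes the Lindlar step.

3. **Step 4 (dianion alkylation of benzyloxyacetic acid).** The risks are incomplete dianion formation, Wittig-type rearrangement of the α‑benzyloxy carbanion and a low yield with the sensitive bromide. Fallback: move the C–C bond formation to the ester stage. Acylate 5 with benzyloxyacetyl chloride, then alkylate the chelated ester lithium enolate with 2 at −78 °C (below the temperature at which it rearranges) to reach 8 without ever making acid 7.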